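**Retrosynthetic overview**

1. Target 25 comes from 24 by cleavage of all aryl ethers; 24 comes from ynol ether 15 and cyclobutenone 18 by a Danheiser-type benzannulation that builds ring B and, through lactonization of the new phenol, lactone B.
2. Feature used: ring B (C4a', C5', C6', C7', C8', C8a'; chroman-2-one numbering, primed = tetrahydroxy lactone B) carries five oxygens and one carbon substituent (C4'). C6'-C7'-C8'-C8a' with their four oxygens come from a squarate-derived cyclobutenone, C4a'-C5'(O) from an ynol ether, and O1' then closes on C2'.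
3. 15 comes from lactone 4 and thioester 12 by oxidative enolate coupling of C3 with C3'. The slim alkynyl group on C4' stands in for the bulky ring B, so each enolate is attacked opposite its own aryl group (3,4-trans in lactone A; the 3',4'-relationship that becomes cis in lactone B).
4. 4 comes from a Pechmann condensation and an asymmetric conjugate reduction (C4); 12 from a copper-catalysed asymmetric conjugate alkynylation of a cinnamic thioamide with ethoxyacetylene (C4'); 18 from dimethyl squarate.
5. Ring order: ring A with lactone A first (step 1), ring B and lactone B together last (step 10).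

Key step: step 10

Assumptions: unprimed locants are the 5,7-dioxygenated lactone A, primed ones lactone B; the C2' acyl group is carried as an S-methyl thioester (the acyl donor for the lactonization) instead of a methyl ester; the ligand enantiomers named in steps 2 and 5 are those expected to give 4R and 3R, and the mirror-image ligand is used if the opposite sense is met.

**Step 1**
Reactants: 1 3,5-dimethoxyphenol; 2 ethyl 3-(4-methoxyphenyl)-3-oxopropanoate
Product: 3 5,7-dimethoxy-4-(4-methoxyphenyl)-2H-chromen-2-one
Conditions: CF3CO2H, 60 °C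
Reagents that add atoms: none
Why: Pechmann condensation, in which acid-promoted transesterification of the β-keto ester by the phenol, attack of the free ortho carbon on the aryl ketone and dehydration give the 5,7-dioxygenated 4-arylcoumarin, with no stereocenter formed.

**Step 2**
Reactants: 3 5,7-dimethoxy-4-(4-methoxyphenyl)-2H-chromen-2-one
Product: 4 (4R)-5,7-dimethoxy-4-(4-methoxyphenyl)chroman-2-one (lactone A)
Conditions: Cu(OAc)2·H2O (5 mol %), (R)-DTBM-SEGPHOS (5.5 mol %), (EtO)2MeSiH (1.5 equiv), t-BuOH (1.2 equiv), PhMe, 0 °C → rt; aq. NH4F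
Reagents that add atoms: none
Why: Copper hydride-catalysed asymmetric conjugate reduction of a β,β-disubstituted unsaturated lactone, in which the ligated copper hydride delivers hydride to C4 on the face chosen by the chiral bisphosphine (sets C4 as R) and the alcohol protonates the copper enolate, so that the saturated lactone should be released with its carbonyl group intact.

**Step 3**
Reactants: 5 (E)-3-(4-methoxyphenyl)acrylic acid
Product: 7 (E)-3-(4-methoxyphenyl)-N,N-dimethylacrylamide, via acid chloride 6 (not isolated)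
Conditions: (COCl)2, DMF (cat.), CH2Cl2, 0 °C → rt; then Me2NH (3 equiv), THF, 0 °C
Reagents that add atoms: dimethylamine, CNC
Why: Acid chloride formation followed by acylation of a secondary amine, a routine amide synthesis that leaves the E double bond untouched.

**Step 4**
Reactants: 7 (E)-3-(4-methoxyphenyl)-N,N-dimethylacrylamide
Product: 8 (E)-3-(4-methoxyphenyl)-N,N-dimethylprop-2-enethioamide
Conditions: Lawesson's reagent (0.6 equiv), THF, 50 °C
Reagents that add atoms: Lawesson's reagent, COc1ccc(cc1)P1(=S)SP(=S)(S1)c1ccc(OC)cc1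
Why: Thionation of a tertiary amide with Lawesson's reagent by oxygen-sulfur exchange through a four-membered P-S-C-O intermediate, the usual route to α,β-unsaturated thioamides.

**Step 5**
Reactants: 8 (E)-3-(4-methoxyphenyl)-N,N-dimethylprop-2-enethioamide; 9 ethoxyacetylene
Product: 10 (3R)-5-ethoxy-3-(4-methoxyphenyl)-N,N-dimethylpent-4-ynethioamide
Conditions: 9 (2 equiv), [Cu(MeCN)4]PF6 (5 mol %), (R)-DTBM-SEGPHOS (6 mol %), LiOC6H4-4-OMe (5 mol %), THF, rt
Reagents that add atoms: none
Why: Copper-catalysed direct asymmetric conjugate alkynylation of an α,β-unsaturated thioamide, in which monovalent copper and the catalytic lithium aryloxide form the copper acetylide of 9 without strong base, the soft copper centre activates the thiocarbonyl group and the chiral bisphosphine directs the acetylide to one face of the β-carbon (sets C4' as R), while the basic anhydrous medium should spare the acid-sensitive ynol ether.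

**Step 6**
Reactants: 10 (3R)-5-ethoxy-3-(4-methoxyphenyl)-N,N-dimethylpent-4-ynethioamide
Product: 12 S-methyl (3R)-5-ethoxy-3-(4-methoxyphenyl)pent-4-ynethioate, via thioimidate iodide 11 (not isolated)
Conditions: MeI (5 equiv), THF, rt, dark; then pH 7 phosphate buffer, rt
Reagents that add atoms: iodomethane, CI; water, O
Why: S-Methylation of the thioamide gives an S-methyl thioimidate salt whose hydrolysis near neutral pH expels the protonated amine and leaves the thioester, a mild amide-to-thioester exchange that uses no acid able to hydrate the ynol ether and does not touch C4'.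

**Step 7**
Reactants: 4 (4R)-5,7-dimethoxy-4-(4-methoxyphenyl)chroman-2-one; 12 S-methyl (3R)-5-ethoxy-3-(4-methoxyphenyl)pent-4-ynethioate
Product: 15 S-methyl (2S,3R)-2-[(3R,4R)-5,7-dimethoxy-4-(4-methoxyphenyl)-2-oxochroman-3-yl]-5-ethoxy-3-(4-methoxyphenyl)pent-4-ynethioate, via lactone enolate 13 (not isolated), via thioester enolate 14 (not isolated)
Conditions: 4 (2 equiv) and 12 added to LiN(iPr)2 (3.1 equiv), THF, −78 °C; then Cu(O2CCH(Et)Bu)2 (3.2 equiv), −78 → −20 °C
Reagents that add atoms: none
Why: Oxidative heterocoupling of two lithium enolates by a divalent copper carboxylate (single-electron oxidation and C-C bond formation), in which the lactone enolate is attacked opposite its pseudo-axial C4 aryl group (sets C3 as R, 3,4-trans) and the thioester enolate reacts in the allylic-strain-controlled conformer with C4'-H in the enolate plane, on the face of the slim alkynyl group and opposite the C4' aryl group (sets C3' as S).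

**Step 8**
Reactants: 16 dimethyl squarate
Product: 17 4-hydroxy-2,3-dimethoxycyclobut-2-en-1-one (racemic)
Conditions: LiAlH(OtBu)3 (1.05 equiv), THF, −78 → −40 °C; aq. potassium sodium tartrate
Reagents that add atoms: none
Why: Chemoselective 1,2-reduction of one vinylogous ester carbonyl of a squarate diester by a bulky, mild hydride, which should stop at the 4-hydroxycyclobutenone, whose carbinol carbon later becomes aromatic so that its configuration is irrelevant.

**Step 9**
Reactants: 17 4-hydroxy-2,3-dimethoxycyclobut-2-en-1-one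
Product: 18 4-(tert-butyldimethylsilyloxy)-2,3-dimethoxycyclobut-2-en-1-one (racemic)
Conditions: TBSCl, imidazole, CH2Cl2, 0 °C
Reagents that add atoms: tert-butyldimethylsilyl chloride, CC(C)(C)[Si](C)(C)Cl
Why: Imidazole-promoted silylation of a secondary alcohol, run cold and base-buffered so that the sensitive hydroxycyclobutenone does not lose methanol.

**Step 10**
Reactants: 15 S-methyl (2S,3R)-2-[(3R,4R)-5,7-dimethoxy-4-(4-methoxyphenyl)-2-oxochroman-3-yl]-5-ethoxy-3-(4-methoxyphenyl)pent-4-ynethioate; 18 4-(tert-butyldimethylsilyloxy)-2,3-dimethoxycyclobut-2-en-1-one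
Product: 24 (3R,3'S,4R,4'R)-8'-(tert-butyldimethylsilyloxy)-5'-ethoxy-5,6',7,7'-tetramethoxy-4,4'-bis(4-methoxyphenyl)-[3,3'-bichromane]-2,2'-dione, via vinylketene 19 (not isolated), via vinylcyclobutenone 20 (not isolated), via dienylketene 21 (not isolated), via cyclohexadienone 22 (not isolated), via phenol thioester 23 (not isolated)
Conditions: 18 (1.8 equiv), PhMe (0.2 M, degassed), 85 °C, slow Ar sweep; then 2-hydroxypyridine (0.2 equiv), 105 °C
Reagents that add atoms: none
Why: Proposed new method: heating opens 18 by 4π electrocyclic ring opening (silyloxy group rotating outward) to the trioxygenated vinylketene 19, which adds [2+2] across the electron-rich alkyne of 15 to give the 2-vinylcyclobutenone 20 (bonds C8a'-C4a' and C5'-C6'); 4π opening of 20 to the dienylketene 21 and 6π electrocyclization (bond C8a'-C8') give the cyclohexadienone 22, which tautomerizes to the phenol 23. The closest known reaction is the Danheiser benzannulation of cyclobutenones with alkoxy- and siloxyalkynes, and thermal opening of squarate-derived 4-oxy-2,3-dialkoxycyclobutenones to vinylketenes is established in Moore-type ring expansions; new is the use of a fully oxygenated 4-silyloxycyclobutenone as the intermolecular vinylketene partner together with in situ lactonization. Ring B closes by the 6π electrocyclization of 21, and lactone B closes by 6-exo-trig acyl substitution of the C8a' hydroxyl on the C2' thioester with loss of methanethiol, helped by the fully substituted arene next to C4' and by 2-hydroxypyridine as a neutral acyl-transfer catalyst. No stereocenter is formed: C3, C4, C3' and C4' are not touched by the pericyclic steps in a neutral, aprotic medium, so the acyclic C3'/C4' relationship set in step 7 is carried into the 3',4'-cis lactone B. The step needs one orientation of the ketene-alkyne union, bonding of the nucleophilic alkyne carbon (C4a', β to the ethoxy group) to the ketene carbonyl carbon, which the polarization of the ynol ether secures and which puts the hydroxyl next to the C4' chain; a direct [4+2] path with the same orientation would only exchange the silyl and methyl ethers on ring B and would lead to the same target after step 11.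

**Step 11**
Reactants: 24 (3R,3'S,4R,4'R)-8'-(tert-butyldimethylsilyloxy)-5'-ethoxy-5,6',7,7'-tetramethoxy-4,4'-bis(4-methoxyphenyl)-[3,3'-bichromane]-2,2'-dione
Product: 25 (3R,3'S,4R,4'R)-5,5',6',7,7',8'-hexahydroxy-4,4'-bis(4-hydroxyphenyl)-[3,3'-bichromane]-2,2'-dione (CNP0064734.4)
Conditions: BBr3 (16 equiv), CH2Cl2, −78 → 0 °C; MeOH, then H2O, under Ar; reversed-phase chromatography (0.1 % HCO2H)
Reagents that add atoms: none
Why: Lewis acid-mediated cleavage of the aryl methyl, ethyl and silyl ethers by BBr3 (boron complexation, bromide attack at the alkyl carbon or at silicon, hydrolysis of the aryl borates on work-up), under which the two aryl lactones should persist and, cold and without base, the enolizable C3 and C3' centers should not equilibrate.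

**Compound list**

1 | 3,5-dimethoxyphenol | COc1cc(O)cc(OC)c1 | starting material
2 | ethyl 3-(4-methoxyphenyl)-3-oxopropanoate | CCOC(=O)CC(=O)c1ccc(OC)cc1 | starting material
3 | 5,7-dimethoxy-4-(4-methoxyphenyl)-2H-chromen-2-one | O=C1Oc2cc(OC)cc(OC)c2C(c2ccc(OC)cc2)=C1 | intermediate
4 | (4R)-5,7-dimethoxy-4-(4-methoxyphenyl)chroman-2-one (lactone A) | O=C1Oc2cc(OC)cc(OC)c2[C@@H](c2ccc(OC)cc2)C1 | intermediate
5 | (E)-3-(4-methoxyphenyl)acrylic acid | COc1ccc(/C=C/C(O)=O)cc1 | starting material
6 | (E)-3-(4-methoxyphenyl)acryloyl chloride (not isolated) | COc1ccc(/C=C/C(Cl)=O)cc1 | intermediate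
7 | (E)-3-(4-methoxyphenyl)-N,N-dimethylacrylamide | COc1ccc(/C=C/C(=O)N(C)C)cc1 | intermediate
8 | (E)-3-(4-methoxyphenyl)-N,N-dimethylprop-2-enethioamide | COc1ccc(/C=C/C(=S)N(C)C)cc1 | intermediate
9 | ethoxyacetylene | CCOC#C | starting material
10 | (3R)-5-ethoxy-3-(4-methoxyphenyl)-N,N-dimethylpent-4-ynethioamide | CN(C)C(=S)C[C@H](c1ccc(OC)cc1)C#COCC | intermediate
11 | [(3R)-5-ethoxy-3-(4-methoxyphenyl)-1-(methylsulfanyl)pent-4-yn-1-ylidene]dimethylammonium iodide (not isolated) | C[N+](C)=C(SC)C[C@H](c1ccc(OC)cc1)C#COCC.[I-] | intermediate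
12 | S-methyl (3R)-5-ethoxy-3-(4-methoxyphenyl)pent-4-ynethioate | CSC(=O)C[C@H](c1ccc(OC)cc1)C#COCC | intermediate
13 | lithium enolate of 4 (not isolated) | [Li+].[O-]C1=C[C@H](c2ccc(OC)cc2)c2c(OC)cc(OC)cc2O1 | intermediate
14 | lithium enolate of 12 (not isolated) | [Li+].[O-]C(SC)=C[C@H](c1ccc(OC)cc1)C#COCC | intermediate
15 | S-methyl (2S,3R)-2-[(3R,4R)-5,7-dimethoxy-4-(4-methoxyphenyl)-2-oxochroman-3-yl]-5-ethoxy-3-(4-methoxyphenyl)pent-4-ynethioate | O=C1Oc2cc(OC)cc(OC)c2[C@@H](c2ccc(OC)cc2)[C@@H]1[C@@H](C(=O)SC)[C@H](c1ccc(OC)cc1)C#COCC | intermediate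
16 | dimethyl squarate (3,4-dimethoxycyclobut-3-ene-1,2-dione) | COC1=C(OC)C(=O)C1=O | starting material
17 | 4-hydroxy-2,3-dimethoxycyclobut-2-en-1-one (racemic) | COC1=C(OC)C(O)C1=O | intermediate
18 | 4-(tert-butyldimethylsilyloxy)-2,3-dimethoxycyclobut-2-en-1-one (racemic) | CC(C)(C)[Si](C)(C)OC1C(OC)=C(OC)C1=O | intermediate
19 | (3Z)-4-(tert-butyldimethylsilyloxy)-2,3-dimethoxybuta-1,3-dien-1-one, vinylketene (not isolated) | O=C=C(OC)/C(OC)=C/O[Si](C)(C)C(C)(C)C | intermediate
20 | 2-vinylcyclobutenone from [2+2] addition of 19 to the alkyne of 15, mixture at the new ring carbon (not isolated) | O=C1Oc2cc(OC)cc(OC)c2[C@@H](c2ccc(OC)cc2)[C@@H]1[C@@H](C(=O)SC)[C@H](c1ccc(OC)cc1)C1=C(OCC)C(OC)(/C(OC)=C/O[Si](C)(C)C(C)(C)C)C1=O | intermediate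
21 | dienylketene from ring opening of 20 (not isolated) | O=C1Oc2cc(OC)cc(OC)c2[C@@H](c2ccc(OC)cc2)[C@@H]1[C@@H](C(=O)SC)[C@H](c1ccc(OC)cc1)C(=C=O)C(OCC)=C(OC)C(OC)=CO[Si](C)(C)C(C)(C)C | intermediate
22 | cyclohexa-2,4-dienone from 6π closure of 21 (not isolated) | O=C1Oc2cc(OC)cc(OC)c2[C@@H](c2ccc(OC)cc2)[C@@H]1[C@@H](C(=O)SC)[C@H](c1ccc(OC)cc1)C1=C(OCC)C(OC)=C(OC)C(O[Si](C)(C)C(C)(C)C)C1=O | intermediate
23 | hexasubstituted phenol with the open C2' thioester (not isolated) | O=C1Oc2cc(OC)cc(OC)c2[C@@H](c2ccc(OC)cc2)[C@@H]1[C@@H](C(=O)SC)[C@H](c1ccc(OC)cc1)c1c(OCC)c(OC)c(OC)c(O[Si](C)(C)C(C)(C)C)c1O | intermediate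
24 | (3R,3'S,4R,4'R)-8'-(tert-butyldimethylsilyloxy)-5'-ethoxy-5,6',7,7'-tetramethoxy-4,4'-bis(4-methoxyphenyl)-[3,3'-bichromane]-2,2'-dione | O=C1Oc2cc(OC)cc(OC)c2[C@@H](c2ccc(OC)cc2)[C@@H]1[C@H]1C(=O)Oc2c(O[Si](C)(C)C(C)(C)C)c(OC)c(OC)c(OCC)c2[C@H]1c1ccc(OC)cc1 | intermediate
25 | (3R,3'S,4R,4'R)-5,5',6',7,7',8'-hexahydroxy-4,4'-bis(4-hydroxyphenyl)-[3,3'-bichromane]-2,2'-dione (CNP0064734.4) | O=C1Oc2cc(O)cc(O)c2[C@@H](c2ccc(O)cc2)[C@@H]1[C@H]1C(=O)Oc2c(O)c(O)c(O)c(O)c2[C@H]1c1ccc(O)cc1 | target

**Step count**

Total steps: 11.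
Longest linear sequence: 7 steps (5 → 7 → 8 → 10 → 12 → 15 → 24 → 25; steps 3, 4, 5, 6, 7, 10, 11).

**Steps most likely to fail**

1. Step 10 (bears the label).
- Risk: the trioxygenated vinylketene may dimerize or lose its silyl group faster than it is captured by the hindered internal ynol ether. The ynol ether may lose ethylene by retro-ene reaction at the temperature the ring opening needs. Released methanethiol may add to unreacted ynol ether.
- Fallback (known reactions only; sets out from 6 and 4, comes back at 25): ring B is brought in as a preformed pentamethoxyphenyl group. Acid chloride 6 is N-acylated with the lithium salt of (R)-4-phenyloxazolidin-2-one to give (R)-3-[(E)-3-(4-methoxyphenyl)acryloyl]-4-phenyloxazolidin-2-one F2. The Grignard reagent made from 1-bromo-2,3,4,5,6-pentamethoxybenzene F1 (Mg, THF) is added with CuBr·SMe2 (−40 → −10 °C); the chelated s-cis imide is attacked opposite the 4-phenyl group, which should give (R)-3-[(3R)-3-(4-methoxyphenyl)-3-(2,3,4,5,6-pentamethoxyphenyl)propanoyl]-4-phenyloxazolidin-2-one F3 with C4' set. The aryl group delivered by copper is chosen as the pentamethoxyphenyl group so that the (R)-auxiliary gives both the required C4' and the required C3' configuration. Oxidative heterocoupling of the lithium enolates of F3 and 4 (LiN(iPr)2; Fe(acac)3, THF, −78 °C → rt) follows; the auxiliary shields one face of the imide enolate (sets C3') and 4 reacts trans to its aryl group, which should give the coupled imide (R)-3-{(2S,3R)-2-[(3R,4R)-5,7-dimethoxy-4-(4-methoxyphenyl)-2-oxochroman-3-yl]-3-(4-methoxyphenyl)-3-(2,3,4,5,6-pentamethoxyphenyl)propanoyl}-4-phenyloxazolidin-2-one F4. BBr3 then cleaves all nine methyl ethers, and one of the two equivalent ortho hydroxyls of the pentahydroxyphenyl ring closes lactone B on the imide carbonyl with loss of the auxiliary, giving 25.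

2. Step 7.
- Risk: homocoupling of either enolate may compete with cross-coupling of two similar ester-type enolates. The aryl ester enolate may fragment to a ketene and phenoxide on warming. The product may be deprotonated by remaining enolate, eroding C3 and C3'.
- Fallback (sets out from 4 and 12, comes back at 15): the two partners are given fixed roles. 4 is brominated through its lithium enolate (LiN(SiMe3)2, then N-bromosuccinimide, −78 °C) to (3S,4R)-3-bromo-5,7-dimethoxy-4-(4-methoxyphenyl)chroman-2-one F5. 12 is converted (LiN(iPr)2, Me3SiCl, −78 °C) into its ketene silyl S,O-acetal, [(3R)-5-ethoxy-3-(4-methoxyphenyl)-1-(methylsulfanyl)pent-1-en-4-yn-1-yl]oxytrimethylsilane F6. Visible-light photoredox coupling (fac-Ir(ppy)3, blue light, 2,6-lutidine, MeCN, rt) reduces F5 to the electrophilic C3 radical, which should add to the electron-rich C3' terminus of F6 on the face opposite the C4' aryl group and trans to the C4 aryl group. Oxidation of the adduct radical and loss of the silyl group give 15.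

3. Step 5.
- Risk: the copper acetylide of the small alkoxyalkyne may oligomerize or hold the catalyst so that turnover stops, or the small alkyne may be delivered with poor facial discrimination.
- Fallback (sets out from 8 and 9, comes back at 15): 9 is converted into ethoxyethynylmagnesium bromide (EtMgBr, THF) and added in stoichiometric amount to 8, since α,β-unsaturated thioamides accept Grignard reagents in the conjugate sense. This gives racemic 5-ethoxy-3-(4-methoxyphenyl)-N,N-dimethylpent-4-ynethioamide F7. The conditions of step 6 convert it into racemic S-methyl 5-ethoxy-3-(4-methoxyphenyl)pent-4-ynethioate F8. The coupling of step 7 with enantiopure 4 then gives 15 together with the diastereomer that arises from the (3S)-thioester, S-methyl (2R,3S)-2-[(3R,4R)-5,7-dimethoxy-4-(4-methoxyphenyl)-2-oxochroman-3-yl]-5-ethoxy-3-(4-methoxyphenyl)pent-4-ynethioate F9, which is removed by chromatography. C4' is then fixed by separation instead of by catalysis.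

**Further compounds**

F1 | step 10 | 1-bromo-2,3,4,5,6-pentamethoxybenzene | COc1c(Br)c(OC)c(OC)c(OC)c1OC
F2 | step 10 | (R)-3-[(E)-3-(4-methoxyphenyl)acryloyl]-4-phenyloxazolidin-2-one | COc1ccc(/C=C/C(=O)N2[C@H](c3ccccc3)COC2=O)cc1
F3 | step 10 | (R)-3-[(3R)-3-(4-methoxyphenyl)-3-(2,3,4,5,6-pentamethoxyphenyl)propanoyl]-4-phenyloxazolidin-2-one | O=C(C[C@H](c1ccc(OC)cc1)c1c(OC)c(OC)c(OC)c(OC)c1OC)N1[C@H](c2ccccc2)COC1=O
F4 | step 10 | (R)-3-{(2S,3R)-2-[(3R,4R)-5,7-dimethoxy-4-(4-methoxyphenyl)-2-oxochroman-3-yl]-3-(4-methoxyphenyl)-3-(2,3,4,5,6-pentamethoxyphenyl)propanoyl}-4-phenyloxazolidin-2-one | O=C1Oc2cc(OC)cc(OC)c2[C@@H](c2ccc(OC)cc2)[C@@H]1[C@@H](C(=O)N1[C@H](c2ccccc2)COC1=O)[C@H](c1ccc(OC)cc1)c1c(OC)c(OC)c(OC)c(OC)c1OC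
F5 | step 7 | (3S,4R)-3-bromo-5,7-dimethoxy-4-(4-methoxyphenyl)chroman-2-one | O=C1Oc2cc(OC)cc(OC)c2[C@@H](c2ccc(OC)cc2)[C@@H]1Br
F6 | step 7 | [(3R)-5-ethoxy-3-(4-methoxyphenyl)-1-(methylsulfanyl)pent-1-en-4-yn-1-yl]oxytrimethylsilane | C[Si](C)(C)OC(SC)=C[C@H](c1ccc(OC)cc1)C#COCC
F7 | step 5 | racemic 5-ethoxy-3-(4-methoxyphenyl)-N,N-dimethylpent-4-ynethioamide | CCOC#CC(CC(=S)N(C)C)c1ccc(OC)cc1
F8 | step 5 | racemic S-methyl 5-ethoxy-3-(4-methoxyphenyl)pent-4-ynethioate | CSC(=O)CC(c1ccc(OC)cc1)C#COCC
F9 | step 5 | S-methyl (2R,3S)-2-[(3R,4R)-5,7-dimethoxy-4-(4-methoxyphenyl)-2-oxochroman-3-yl]-5-ethoxy-3-(4-methoxyphenyl)pent-4-ynethioate | O=C1Oc2cc(OC)cc(OC)c2[C@@H](c2ccc(OC)cc2)[C@@H]1[C@H](C(=O)SC)[C@@H](c1ccc(OC)cc1)C#COCC
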